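The data come from a simulation for an exercise, and the scatter is random.

What is left of the enzyme after Z has taken its share is the amount we follow in these flasks.

| flask | J | E | Z | remark | time |
|---|---|---|---|---|---|
| spring | 0.20 M | 48 µM | 25 µM | run made earlier |  |
| midnight | 0.20 M | 36 µM | 25 µM | run made earlier |  |
| Tuesday's | 0.20 M | 72 µM | 25 µM |  | 6.0 h |
| Saturday's | 0.20 M | 72 µM | 50 µM |  | 6.0 h |
| Sunday's | 0.20 M | 72 µM | 100 µM |  | 6.0 h |

| run | time / min | Q / % | J / % |
|---|---|---|---|
| spring | 10.0 | 3 | 97 |
| spring | 25.0 | 10 | 90 |
| spring | 50.0 | 14 | 86 |
| spring | 80.0 | 24 | 73 |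
| midnight | 6.00 | 4 | 98 |
| midnight | 12.0 | 1 | 97 |
| midnight | 30.0 | 7 | 95 |
| midnight | 80.0 | 12 | 89 |

(readings scatter by 1.5 percentage points)

- "hardly changes" means that all values lie within two and a half points (for a concentration: within two and a half percent of the largest)

1. amount of Q at the end, in percent of the J charged for Tuesday's, Saturday's, Sunday's, in this order
2. the shape of the row from first to last (rises, then falls / rises all the way / falls, then rises / hardly changes / falls all the way)

The spring and midnight flasks look nearly the same, with equal J and equal Z and a factor of 1.33 between their charges of E. Yet at 80.0 min the spring flask reads 24% of Q, twice the midnight flask's 12%. Take Z to bind E one to one and for good, and call the charge of E minus the charge of Z the leftover enzyme: 47.0 µM in Tuesday's flask, 23.0 µM in the spring flask and 11.0 µM in the midnight flask. The spring leftover is twice the midnight one, so we read the spring flask as ending ahead because it holds more working enzyme.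

We reckon from both ends. In Sunday's flask the charge of Z exceeds the charge of E by 28.0 µM, so on this view the leftover is nil and we expect Q near zero. In Tuesday's flask, 6.0 h at this leftover equals 9.20 spring stretches of 80.0 min. If each stretch keeps the 73% of J read in the spring flask, which the readings can't confirm, we reckon Q in Tuesday's flask at 94.5%. Saturday's leftover of 22.0 µM gives 74.2% the same way.

The forecast says 95%, 80% and 1%, a row that falls all the way, on the view that “Z titrates E about 1:1 and tightly”. Its Saturday's figure stands above ours.

The flasks give 76.6%, 60.8% and 1.53%, a row that falls all the way, with Tuesday's below both the forecast and our figure.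

    J + E → Q + E, rate k1*[J]^2.5*[E]/(1 + ([J]/Kh1)^2.5) (0.160 M, k = 2.60 × 10⁵ L²·⁵ mol⁻²·⁵ h⁻¹)
    E + Z → X (k = 7.00 × 10⁵ L mol⁻¹ h⁻¹)

In Tuesday's flask E passes into X with a half-life of 2.4 min, with the other concentrations held at their charge, far shorter than the 1.25 h by which half of the turnover of J into Q up to 6.0 h is done. At 1.80 h E stands there at 65.3% of the catalyst charged, the leftover's 65.3% of the charge, and at 6.00 h Z, the limiting reagent of that binding, stands at 0%. Saturday's leftover of 22.0 µM is 30.6% of the charge, and E in Saturday's flask stands at 30.6% at 6.00 h.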